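**Retrosynthetic overview**
1. Target 18 ⇐ singlet-oxygen ene reaction on the Δ4 alkene of angelate 17 (sets 5α-OOH and the 4(15)-methylene) ⇐ angeloylation and Luche reduction of enone 13.
2. Acrylate 13 ⇐ Wittig methylenation of α-keto ester 12; C7 is set by base equilibration of 12 to the equatorial epimer.
3. Key C7–C11 bond: 12 ⇐ 1,6-addition of a masked glyoxylate acyl anion (ethyl 1,3-dithiane-2-carboxylate) to the 4,6-dien-3-one 8, joining a latent ketone carbon to an electrophilic dienone terminus.
4. 8 ⇐ dehydrogenation of octalone 7 ⇐ auxiliary-controlled Robinson annulation of 2-methylcyclohexanone with ethyl vinyl ketone (sets C10).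
5. Ring order: ring B is the starting cyclohexanone; ring A is closed in step 2; no further rings are formed.

Assumption: step 2 gives 7 in about 90% ee, and one low-temperature recrystallisation of 7 (or of crystalline 12) is taken to bring the series to a single enantiomer. Positions are given in eudesmane numbering (C3 carbinol, C4/C15, C5, C7, C10 angular, C11–C13 side chain).

**Step 1**
Reactants: 1 2-methylcyclohexanone; 2 (R)-1-phenylethylamine
Product: 3 (R)-N-(2-methylcyclohexylidene)-1-phenylethanamine (E/Z and ring-epimer mixture)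
Conditions: TsOH (cat.), toluene, reflux, Dean–Stark
Reagents that add atoms: none
Why: Acid-catalysed ketimine condensation with azeotropic water removal; the imine equilibrates with its more substituted secondary enamine, so no ring stereocentre is fixed yet.

**Step 2**
Reactants: 3 imine; 4 ethyl vinyl ketone (pent-1-en-3-one)
Product: 7 (S)-1,4a-dimethyl-4,4a,5,6,7,8-hexahydronaphthalen-2(3H)-one, via Michael-adduct imine 5 (not isolated), via diketone 6 (not isolated)
Conditions: THF, 40 °C, 3 d; then 10% aq. AcOH, rt; then NaOMe, MeOH, 60 °C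
Reagents that add atoms: none
Why: d'Angelo deracemising Michael addition, in which the secondary enamine adds to the enone through a compact aza-ene-like transition state anti to the auxiliary phenyl group and sets the quaternary carbon as S (10β-methyl); hydrolysis and intramolecular aldol condensation (Robinson annulation) then close ring A.

**Step 3**
Reactants: 7 octalone
Product: 8 (S)-1,4a-dimethyl-4,4a,5,6-tetrahydronaphthalen-2(3H)-one (the 4,6-dien-3-one)
Conditions: chloranil (1.3 equiv), t-BuOH, reflux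
Reagents that add atoms: none
Why: Quinone dehydrogenation of a Δ4-3-ketone through its 3,5-dienol (hydride loss from C7) gives the linear dienone; C10 is untouched.

**Step 4 (key step)**
Reactants: 8 dienone; 9 ethyl 1,3-dithiane-2-carboxylate
Product: 10 ethyl 2-[(4aS)-4a,8-dimethyl-7-oxo-1,2,3,4,4a,5,6,7-octahydronaphthalen-2-yl]-1,3-dithiane-2-carboxylate (epimers at C7, 7α expected major)
Conditions: 9 (1.5 equiv), KHMDS (1.4 equiv), THF–DMPU, −78 °C; add 8, −78 °C → rt; AcOH; then DBU (cat.), CH2Cl2, rt
Reagents that add atoms: none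
Why: Proposed new method: the soft, ester-stabilised 2-dithianyl anion (a masked RO2C–C(=O)⁻ acyl anion) should add 1,6 at C7 because the β-carbon C5 is fully substituted and 1,2-addition is reversible, and DBU returns the enone to conjugation; the closest known reactions are 1,4-additions of this anion to cyclohexenones and 1,6-Michael additions of malonate or nitromethane to steroidal 4,6-dien-3-ones; attack anti to the angular methyl should favour 7α, which is corrected in step 5.

**Step 5**
Reactants: 10 dithiane adduct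
Product: 12 methyl 2-[(2R,4aS)-4a,8-dimethyl-7-oxo-1,2,3,4,4a,5,6,7-octahydronaphthalen-2-yl]-2-oxoacetate, via ethyl keto ester 11 (not isolated)
Conditions: PhI(OCOCF3)2 (1.5 equiv), MeCN–H2O 9:1, 0 °C; then K2CO3 (0.3 equiv), MeOH, rt
Reagents that add atoms: water, O; methanol, CO
Why: Stork–Zhao oxidative dethioketalisation unmasks the α-keto ester; C7–H is now α to a ketone, so carbonate in methanol equilibrates C7 to the equatorial 7β (R) epimer (estimated 6–9:1, minor epimer recycled) and transesterifies the activated ester to the methyl ester.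

**Step 6**
Reactants: 12 keto ester
Product: 13 methyl 2-[(2R,4aS)-4a,8-dimethyl-7-oxo-1,2,3,4,4a,5,6,7-octahydronaphthalen-2-yl]prop-2-enoate (methyl 3-oxoeudesma-4,11(13)-dien-12-oate)
Conditions: Ph3PCH3Br (1.3 equiv), KOt-Bu (1.2 equiv), THF, 0 °C; then 12, −78 → 0 °C
Reagents that add atoms: methyltriphenylphosphonium bromide, C[P+](c1ccccc1)(c1ccccc1)c1ccccc1.[Br-]
Why: Wittig methylenation is chemoselective for the strongly electrophilic α-keto ester carbonyl over the hindered conjugated C3 ketone and gives the α-substituted acrylate without touching C7 or C10.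

**Step 7**
Reactants: 13 enone
Product: 14 methyl 2-[(2R,4aS,7S)-7-hydroxy-4a,8-dimethyl-1,2,3,4,4a,5,6,7-octahydronaphthalen-2-yl]prop-2-enoate (3β-alcohol)
Conditions: NaBH4, CeCl3·7H2O, MeOH, −78 → −40 °C
Reagents that add atoms: none
Why: Luche 1,2-reduction, in which hydride adds axially from the α-face (anti to the 10β-methyl) and gives the pseudo-equatorial 3β (S) allylic alcohol; the acrylate does not react at this temperature.

**Step 8**
Reactants: 14 allylic alcohol; 15 angelic acid ((Z)-2-methylbut-2-enoic acid)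
Product: 17 methyl 2-[(2R,4aS,7S)-4a,8-dimethyl-7-{[(2Z)-2-methylbut-2-enoyl]oxy}-1,2,3,4,4a,5,6,7-octahydronaphthalen-2-yl]prop-2-enoate, via mixed anhydride 16 (not isolated)
Conditions: 15, 2,4,6-trichlorobenzoyl chloride, Et3N, toluene, rt; then 14, 75 °C (no DMAP)
Reagents that add atoms: none
Why: Yamaguchi-type mixed-anhydride esterification, in which the alcohol attacks the less hindered angeloyl carbonyl with retention at C3; omitting DMAP avoids Z→E isomerisation to the tiglate.

**Step 9**
Reactants: 17 angelate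
Product: 18 methyl 2-[(2R,4aS,7S,8aS)-8a-hydroperoxy-4a-methyl-8-methylidene-7-{[(2Z)-2-methylbut-2-enoyl]oxy}decahydronaphthalen-2-yl]prop-2-enoate (target)
Conditions: O2, tetraphenylporphyrin (1 mol%), CH2Cl2, white LED, 0 °C; no reductive work-up
Reagents that add atoms: oxygen (as singlet oxygen), O=O
Why: Schenck ene reaction at the only electron-rich (tetrasubstituted) alkene, where oxygen bonds to C5 on the α-face anti to the 10β-methyl and takes a C15 methyl hydrogen (C3–H is deactivated by the geminal acyloxy group and C6–Hα is poorly aligned), giving the 5α (S) hydroperoxide and the 4(15)-methylene; the acrylate and angelate are too electron-poor to react.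

**Compound list**
1 | 2-methylcyclohexanone (racemic) | CC1CCCCC1=O | starting material
2 | (R)-1-phenylethylamine | C[C@@H](N)c1ccccc1 | starting material
3 | (R)-N-(2-methylcyclohexylidene)-1-phenylethanamine | C[C@@H](N=C1CCCCC1C)c1ccccc1 | intermediate
4 | ethyl vinyl ketone | C=CC(=O)CC | starting material
5 | (R)-N-[(2S)-2-methyl-2-(3-oxopentyl)cyclohexylidene]-1-phenylethanamine | C[C@@H](N=C1CCCC[C@@]1(C)CCC(=O)CC)c1ccccc1 | intermediate
6 | (S)-2-methyl-2-(3-oxopentyl)cyclohexan-1-one | O=C1CCCC[C@@]1(C)CCC(=O)CC | intermediate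
7 | (S)-1,4a-dimethyl-4,4a,5,6,7,8-hexahydronaphthalen-2(3H)-one | CC1=C2CCCC[C@@]2(C)CCC1=O | intermediate
8 | (S)-1,4a-dimethyl-4,4a,5,6-tetrahydronaphthalen-2(3H)-one | CC1=C2C=CCC[C@@]2(C)CCC1=O | intermediate
9 | ethyl 1,3-dithiane-2-carboxylate | CCOC(=O)C1SCCCS1 | starting material
10 | ethyl 2-[(4aS)-4a,8-dimethyl-7-oxo-1,2,3,4,4a,5,6,7-octahydronaphthalen-2-yl]-1,3-dithiane-2-carboxylate (C7 epimers) | CCOC(=O)C1(SCCCS1)C1CC[C@@]2(C)CCC(=O)C(C)=C2C1 | intermediate
11 | ethyl 2-[(4aS)-4a,8-dimethyl-7-oxo-1,2,3,4,4a,5,6,7-octahydronaphthalen-2-yl]-2-oxoacetate (C7 epimers) | CCOC(=O)C(=O)C1CC[C@@]2(C)CCC(=O)C(C)=C2C1 | intermediate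
12 | methyl 2-[(2R,4aS)-4a,8-dimethyl-7-oxo-1,2,3,4,4a,5,6,7-octahydronaphthalen-2-yl]-2-oxoacetate | COC(=O)C(=O)[C@@H]1CC[C@@]2(C)CCC(=O)C(C)=C2C1 | intermediate
13 | methyl 3-oxoeudesma-4,11(13)-dien-12-oate (7R,10S) | C=C(C(=O)OC)[C@@H]1CC[C@@]2(C)CCC(=O)C(C)=C2C1 | intermediate
14 | methyl 3β-hydroxyeudesma-4,11(13)-dien-12-oate (3S,7R,10S) | C=C(C(=O)OC)[C@@H]1CC[C@@]2(C)CC[C@H](O)C(C)=C2C1 | intermediate
15 | angelic acid | C/C=C(/C)C(=O)O | starting material
16 | angelic 2,4,6-trichlorobenzoic anhydride | C/C=C(/C)C(=O)OC(=O)c1c(Cl)cc(Cl)cc1Cl | intermediate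
17 | methyl 3β-angeloyloxyeudesma-4,11(13)-dien-12-oate (3S,7R,10S) | C=C(C(=O)OC)[C@@H]1CC[C@@]2(C)CC[C@H](OC(=O)/C(C)=C\C)C(C)=C2C1 | intermediate
18 | methyl 3β-angeloyloxy-5α-hydroperoxyeudesma-4(15),11(13)-dien-12-oate (3S,5S,7R,10S) | C=C(C(=O)OC)[C@@H]1CC[C@@]2(C)CC[C@H](OC(=O)/C(C)=C\C)C(=C)[C@]2(OO)C1 | target

**Totals**
Total step count: 9. Longest linear sequence: 9 steps (from 1).

**Three steps most likely to fail**

Step 4: the hindered anion may add slowly, add 1,2, or give an unfavourable C7 mixture. The fallback sets out again from 8 and uses a reversible, DBU-catalysed 1,6-Michael addition of methyl nitroacetate (MeCN, 40 °C), which places the new substituent equatorial under thermodynamic control and gives methyl 2-[(2R,4aS)-4a,8-dimethyl-7-oxo-1,2,3,4,4a,5,6,7-octahydronaphthalen-2-yl]-2-nitroacetate F1. An oxidative Nef reaction of its nitronate (K2CO3, MeOH, then buffered Oxone, 0 °C) gives the keto ester and the route is rejoined at 12.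

Step 6: the basic ylide may enolise the keto ester or touch the C3 ketone. The fallback sets out from 12 and uses a Peterson olefination: Me3SiCH2MgCl with CeCl3 (THF, −78 °C) adds only to the keto ester carbonyl to give methyl 2-[(2R,4aS)-4a,8-dimethyl-7-oxo-1,2,3,4,4a,5,6,7-octahydronaphthalen-2-yl]-2-hydroxy-3-(trimethylsilyl)propanoate F2. BF3·OEt2 then triggers elimination to the methylene compound and the route is rejoined at 13.

Step 9: hydrogen abstraction from C3 or C6 could give the enol ester or the 4α-hydroperoxy-5-ene instead. The fallback sets out from 17: mCPBA with NaHCO3 epoxidises the tetrasubstituted alkene from the α-face to give methyl 3β-angeloyloxy-4α,5α-epoxyeudesm-11(13)-en-12-oate F3. Cp2TiCl (from Cp2TiCl2 and Mn, THF) opens the epoxide by a radical path with loss of a C15 hydrogen to give methyl 3β-angeloyloxy-5α-hydroxyeudesma-4(15),11(13)-dien-12-oate F4. Ethereal H2O2 with catalytic TsOH at 0 °C then exchanges the tertiary allylic hydroxyl for hydroperoxide through the allyl cation, captured at C5 from the α-face, and the route is rejoined at 18.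

**Further compounds**
F1 | step 4 | methyl 2-[(2R,4aS)-4a,8-dimethyl-7-oxo-1,2,3,4,4a,5,6,7-octahydronaphthalen-2-yl]-2-nitroacetate | COC(=O)C([N+](=O)[O-])[C@@H]1CC[C@@]2(C)CCC(=O)C(C)=C2C1
F2 | step 6 | methyl 2-[(2R,4aS)-4a,8-dimethyl-7-oxo-1,2,3,4,4a,5,6,7-octahydronaphthalen-2-yl]-2-hydroxy-3-(trimethylsilyl)propanoate | COC(=O)C(O)(C[Si](C)(C)C)[C@@H]1CC[C@@]2(C)CCC(=O)C(C)=C2C1
F3 | step 9 | methyl 3β-angeloyloxy-4α,5α-epoxyeudesm-11(13)-en-12-oate | C=C(C(=O)OC)[C@@H]1CC[C@@]2(C)CC[C@H](OC(=O)/C(C)=C\C)[C@@]3(C)O[C@@]23C1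
F4 | step 9 | methyl 3β-angeloyloxy-5α-hydroxyeudesma-4(15),11(13)-dien-12-oate | C=C(C(=O)OC)[C@@H]1CC[C@@]2(C)CC[C@H](OC(=O)/C(C)=C\C)C(=C)[C@]2(O)C1
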